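**Plan**

- Retrosynthetic cuts, in order: (i) the C7(=O)–C1 bond between the ketone carbon and the 3,4,5-trimethoxyphenyl ring; (ii) the C8–O4′ aryl ether bond; (iii) the C1′–C7′ aryl–alkenyl bond.
- Forward: the E-cinnamyl methyl ether chain is joined to the guaiacyl ring first (Suzuki coupling), the lactate unit is attached through O4′ (Mitsunobu), the ester is turned into an S-phenyl thiol ester, and the trimethoxyphenyl ring is joined last. No ring is formed and no protecting group is used.
- Stereochemistry: C8 (S) comes from methyl (R)-lactate with inversion in the Mitsunobu step; the E C7′=C8′ bond comes from the E-alkenylboronate. Both are only carried afterwards.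
- Enabling feature: C7 is a carbonyl carbon bonded on one side to C1 of the symmetric trimethoxyphenyl ring and on the other to C8. C1 is para to the 4-OMe and flanked by H-2/H-6, a position that electrophilic acylation of 1,2,3-trimethoxybenzene does not reach. The C8–H is acidified by both C7=O and the O4′ aryloxy group. A thiol ester at C7 and boron at C1 let the bond form under Pd/Cu catalysis without base, so C8 is not enolized.

Key step: step 5

Assumption: C7 is the ketone carbon, C8 the stereocentre and primed locants belong to the guaiacyl unit; compounds 1, 2, 4, 7 and 9 are taken as commercial.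

**Route**

Step 1
Reactants: 1 4-bromo-2-methoxyphenol; 2 (E)-2-(3-methoxyprop-1-en-1-yl)-4,4,5,5-tetramethyl-1,3,2-dioxaborolane
Product: 3 (E)-2-methoxy-4-(3-methoxyprop-1-en-1-yl)phenol
Conditions: Pd(OAc)2 (2 mol %), SPhos (4 mol %), K3PO4 (3 equiv), 1,4-dioxane/H2O 4:1, 80 °C, Ar
Reagents that add atoms: none
Why: Suzuki–Miyaura coupling, in which the alkenyl pinacol boronate should transmetalate with retention so that the E geometry of 2 is copied into C7′=C8′, while the free phenol is tolerated as its phenoxide under aqueous phosphate.

Step 2
Reactants: 3 (E)-2-methoxy-4-(3-methoxyprop-1-en-1-yl)phenol; 4 methyl (R)-lactate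
Product: 5 methyl (2S)-2-{2-methoxy-4-[(1E)-3-methoxyprop-1-en-1-yl]phenoxy}propanoate
Conditions: PPh3 (1.3 equiv), DIAD (1.3 equiv), THF, 0 °C → rt
Reagents that add atoms: none
Why: Mitsunobu etherification, in which the phenoxide of 3 should displace the oxyphosphonium of the secondary lactate carbinol by SN2 with clean inversion, so that (R)-4 sets C8 as S.

Step 3
Reactants: 5 methyl (2S)-2-{2-methoxy-4-[(1E)-3-methoxyprop-1-en-1-yl]phenoxy}propanoate
Product: 6 (2S)-2-{2-methoxy-4-[(1E)-3-methoxyprop-1-en-1-yl]phenoxy}propanoic acid
Conditions: LiOH·H2O (1.5 equiv), THF/H2O 3:1, 0 °C; then 1 M HCl to pH 3 at 0 °C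
Reagents that add atoms: lithium hydroxide, [Li+].[OH-]
Why: Saponification (BAc2) of the α-aryloxy-activated ester should be fast at 0 °C and outrun enolization, giving a carboxylate that resists α-deprotonation, so C8 stays untouched; the allylic methyl ether and the alkene are inert to hydroxide and to brief cold acidification.

Step 4
Reactants: 6 (2S)-2-{2-methoxy-4-[(1E)-3-methoxyprop-1-en-1-yl]phenoxy}propanoic acid; 7 thiophenol
Product: 8 S-phenyl (2S)-2-{2-methoxy-4-[(1E)-3-methoxyprop-1-en-1-yl]phenoxy}propanethioate
Conditions: DCC (1.1 equiv), HOBt (1.1 equiv), EtOAc, 0 °C → rt, Ar, dark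
Reagents that add atoms: none
Why: Carbodiimide/HOBt thioesterification, the base-free protocol used for configurationally labile N-protected α-amino acid thiol esters, should acylate the thiol without amine base or DMAP and therefore without enolizing C8; exclusion of light and oxygen suppresses radical thiol–ene addition to the styrene.

Step 5
Reactants: 8 S-phenyl (2S)-2-{2-methoxy-4-[(1E)-3-methoxyprop-1-en-1-yl]phenoxy}propanethioate; 9 3,4,5-trimethoxyphenylboronic acid
Product: 10 (2S)-2-{2-methoxy-4-[(1E)-3-methoxyprop-1-en-1-yl]phenoxy}-1-(3,4,5-trimethoxyphenyl)propan-1-one, the target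
Conditions: Pd2(dba)3 (2.5 mol %), P(OEt)3 (20 mol %), copper(I) thiophene-2-carboxylate (CuTC, 1.6 equiv), 9 (1.5 equiv), THF, rt → 40 °C, Ar
Reagents that add atoms: none
Why: Liebeskind–Srogl thiol ester–boronic acid cross-coupling: Pd(0) should insert into the C7–S bond of 8, the Cu(I) carboxylate should bind the thiolate on palladium while its carboxylate oxygen activates the boron of 9, the trimethoxyphenyl group is transferred to the acyl-palladium, and reductive elimination forms C7–C1. The closest known case is the ketone synthesis from N-protected α-amino acid S-phenyl thiol esters and arylboronic acids, which runs at room temperature with retention at the α-carbon. No ring is closed and no stereocentre is created; the existing C8 centre should be retained because the medium contains no base, no enolate and no free organometallic nucleophile, and the ketone appears only at reductive elimination, so it cannot be attacked a second time. The step needs chemoselective oxidative addition at C7–S in the presence of the allylic C9′–OMe ether and the C7′=C8′ styrene, which the thiophilic copper-assisted activation of the thiol ester, the poor leaving-group ability of methoxide and the low temperature should secure. The site of acylation on the trimethoxyphenyl ring is fixed at C1 by the position of boron, and 9, being electron-rich and free of ortho substituents, should transmetalate quickly and resist protodeboronation.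

**Compound list**

1 | 4-bromo-2-methoxyphenol | COc1cc(Br)ccc1O | starting material
2 | (E)-2-(3-methoxyprop-1-en-1-yl)-4,4,5,5-tetramethyl-1,3,2-dioxaborolane | COC/C=C/B1OC(C)(C)C(C)(C)O1 | starting material
3 | (E)-2-methoxy-4-(3-methoxyprop-1-en-1-yl)phenol | COC/C=C/c1ccc(O)c(OC)c1 | intermediate
4 | methyl (R)-lactate | C[C@@H](O)C(=O)OC | starting material
5 | methyl (2S)-2-{2-methoxy-4-[(1E)-3-methoxyprop-1-en-1-yl]phenoxy}propanoate | COC/C=C/c1ccc(O[C@@H](C)C(=O)OC)c(OC)c1 | intermediate
6 | (2S)-2-{2-methoxy-4-[(1E)-3-methoxyprop-1-en-1-yl]phenoxy}propanoic acid | COC/C=C/c1ccc(O[C@@H](C)C(=O)O)c(OC)c1 | intermediate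
7 | thiophenol | Sc1ccccc1 | starting material
8 | S-phenyl (2S)-2-{2-methoxy-4-[(1E)-3-methoxyprop-1-en-1-yl]phenoxy}propanethioate | COC/C=C/c1ccc(O[C@@H](C)C(=O)Sc2ccccc2)c(OC)c1 | intermediate
9 | 3,4,5-trimethoxyphenylboronic acid | COc1cc(B(O)O)cc(OC)c1OC | starting material
10 | (2S)-2-{2-methoxy-4-[(1E)-3-methoxyprop-1-en-1-yl]phenoxy}-1-(3,4,5-trimethoxyphenyl)propan-1-one | COC/C=C/c1ccc(O[C@@H](C)C(=O)c2cc(OC)c(OC)c(OC)c2)c(OC)c1 | target

**Step count**

Total steps: 5. Longest linear sequence: 5 (1 → 3 → 5 → 6 → 8 → 10).

**Steps most likely to fail**

Step 5. The coupling may suffer from slow transmetalation with competing protodeboronation or homocoupling of the boronic acid, from palladium-induced ionization of the allylic methyl ether, or from erosion of configuration at C8 by enolization of the product ketone on long contact with the copper carboxylate. The fallback replaces the catalytic coupling by a chelation-controlled acyl substitution. It sets out from acid 6, which is condensed with N,O-dimethylhydroxylamine hydrochloride (EDC·HCl, HOBt, N-methylmorpholine, CH2Cl2, 0 °C) to give the Weinreb amide (2S)-N-methoxy-N-methyl-2-{2-methoxy-4-[(1E)-3-methoxyprop-1-en-1-yl]phenoxy}propanamide F1. Addition of commercial 3,4,5-trimethoxyphenylmagnesium bromide solution in THF at −20 → 0 °C, with inverse quench into cold aqueous NH4Cl, should then return the route at 10. The magnesium-chelated tetrahedral adduct holds the carbonyl masked until the quench, so neither over-addition nor enolization of the ketone is expected.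

Step 4. Activation of the α-aryloxy acid may lead to partial racemization through enol or ketene formation from the activated acyl species, and the thiol may add across the styrene. The fallback builds the thiol ester before the aryloxy stereocentre exists. It sets out from methyl (R)-lactate 4, which is converted with Me2AlSPh (from AlMe3 and thiophenol, CH2Cl2, 0 °C → rt) into S-phenyl (R)-2-hydroxypropanethioate F2. Mitsunobu etherification of phenol 3 with F2 (PPh3, DIAD, THF, 0 °C) should then give thiol ester 8 directly with inversion, so the route is rejoined at 8 and steps 2 to 4 are bypassed.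

Step 2. The redox condensation may stall with the ortho-substituted, only moderately acidic phenol, or inversion fidelity may be eroded. The fallback changes from Mitsunobu activation to a classical sulfonate displacement. It sets out from methyl (R)-lactate 4, which is tosylated (TsCl, Et3N, cat. DMAP, CH2Cl2, 0 °C) to methyl (R)-2-(tosyloxy)propanoate F3. SN2 displacement by the phenoxide of 3 (K2CO3, MeCN, 50 °C) should give ester 5 with inversion, where the route is rejoined.

**Further compounds**

F1 | step 5 | (2S)-N-methoxy-N-methyl-2-{2-methoxy-4-[(1E)-3-methoxyprop-1-en-1-yl]phenoxy}propanamide | COC/C=C/c1ccc(O[C@@H](C)C(=O)N(C)OC)c(OC)c1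
F2 | step 4 | S-phenyl (R)-2-hydroxypropanethioate | C[C@@H](O)C(=O)Sc1ccccc1
F3 | step 2 | methyl (R)-2-(tosyloxy)propanoate | C[C@@H](OS(=O)(=O)c1ccc(C)cc1)C(=O)OC
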